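The ring is disconnected at C1–C2 (C1 acetoxy carbon, C2 methylene, C3 bromo carbon, C4 gem-dimethyl carbon, C5 chloro carbon, C6 ring alkene carbon; side chain C7, C8). The cis-1,3 relationship of O–C1 and Br–C3 across the C2 methylene is exploited. A TiBr4 halo-Prins cyclisation joins the aldehyde carbon C1 to the terminal vinyl carbon C2 and places bromide on C3. This closes the six-membered ring and sets C1 and C3 under control of the C5 stereocentre. The precursor is an acyclic (E)-2-substituted enal with a silyloxy group on C5, a vinyl group on the quaternary C4, and a silyloxymethyl group (C8) syn to C5.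

Key step: step 9

Remarks on the chemistry
- The atom labels C1–C8 above are used for all acyclic intermediates as well.
- The cyclisation places O–C5 trans to O–C1 and Br–C3, which is also the arrangement of Cl–C5 in the target. The later exchange of oxygen for chlorine at C5 must therefore occur with net retention; a backside displacement is not planned.
- The hydroxyl that steers the hydroalumination is the C8 hydroxyl, so the temporary group sits on the C1 oxygen and the permanent silyl ether goes on C8.
- C5 is set by asymmetric reverse prenylation, not by reduction of a ketone flanked by two groups of similar size.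
- Assumption: the B-prenyl reagent made from (−)-Ipc2BH, which derives from (+)-α-pinene, attacks the aldehyde face in the same sense as the parent B-allyl reagent. This gives (S) at C5.

Step 1
Reactants: 1 but-2-yne-1,4-diol
Product: 3 4-[(4-methoxybenzyl)oxy]but-2-yn-1-ol, via monosodium alkoxide 2 (not isolated)
Conditions: NaH, 4-MeOC6H4CH2Cl (0.35 equiv), Bu4NI (cat.), THF/DMF, 0 °C to rt
Reagents that add atoms: 4-methoxybenzyl chloride, COc1ccc(CCl)cc1
Why: Williamson ether synthesis on the symmetrical diol used in excess, so that the monoalkoxide is benzylated once; this masks the oxygen that becomes O–C1 and leaves the C8 hydroxyl free, and no stereocentre is involved.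

Step 2
Reactants: 3 4-[(4-methoxybenzyl)oxy]but-2-yn-1-ol
Product: 5 (2Z)-3-iodo-4-[(4-methoxybenzyl)oxy]but-2-en-1-ol, via cyclic alkenylaluminate 4 (not isolated)
Conditions: NaAlH2(OCH2CH2OCH3)2, THF, 0 °C; EtOAc; I2, −78 °C to 0 °C
Reagents that add atoms: iodine, II
Why: Alkoxide-directed trans-hydroalumination of a propargylic alcohol followed by iodinolysis: hydride goes to C7 and aluminium to C6 inside a five-membered oxaluminacycle, and iodine replaces aluminium with retention, so iodine ends on C6 syn to C8 and the alkene geometry of the target is fixed here.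

Step 3
Reactants: 5 (2Z)-3-iodo-4-[(4-methoxybenzyl)oxy]but-2-en-1-ol
Product: 6 tert-butyl({(2Z)-3-iodo-4-[(4-methoxybenzyl)oxy]but-2-en-1-yl}oxy)diphenylsilane
Conditions: t-BuPh2SiCl, imidazole, CH2Cl2, 0 °C to rt
Reagents that add atoms: tert-butyl(chloro)diphenylsilane, CC(C)(C)[Si](Cl)(c1ccccc1)c1ccccc1
Why: Imidazole-promoted silylation of the primary allylic alcohol; the robust tert-butyldiphenylsilyl ether on the C8 oxygen is chosen to survive the organolithium, oxidant and Lewis acid steps that follow.

Step 4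
Reactants: 6 tert-butyl({(2Z)-3-iodo-4-[(4-methoxybenzyl)oxy]but-2-en-1-yl}oxy)diphenylsilane; 7 N,N-dimethylformamide
Product: 10 (2Z)-4-[(tert-butyldiphenylsilyl)oxy]-2-{[(4-methoxybenzyl)oxy]methyl}but-2-enal, via alkenyllithium 8 (not isolated), via lithium hemiaminal alkoxide 9 (not isolated)
Conditions: t-BuLi (2.1 equiv), Et2O, −78 °C; DMF, −78 °C; aq NH4Cl; used crude at once
Reagents that add atoms: none
Why: Iodine–lithium exchange with retention of alkene geometry, then formylation of the alkenyllithium by DMF (Bouveault aldehyde synthesis), the hemiaminal alkoxide releasing the aldehyde only on work-up, so that the formyl carbon C5 arrives syn to C8; the mixture is kept at −78 °C to suppress 1,4-migration of silicon from oxygen to carbon and loss of the allylic alkoxide.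

Step 5
Reactants: 10 (2Z)-4-[(tert-butyldiphenylsilyl)oxy]-2-{[(4-methoxybenzyl)oxy]methyl}but-2-enal; 11 3-methylbuta-1,2-diene
Product: 14 (4S,5Z)-7-[(tert-butyldiphenylsilyl)oxy]-5-{[(4-methoxybenzyl)oxy]methyl}-3,3-dimethylhepta-1,5-dien-4-ol, via prenylborane 12 (not isolated), via borinate ester 13 (not isolated)
Conditions: (−)-Ipc2BH [from (+)-α-pinene], 11, THF, −25 °C; then 10, −78 °C; NaOH, H2O2, 0 °C
Reagents that add atoms: none
Why: Brown asymmetric allylboration in its reverse-prenylation form: hydroboration of the allene puts boron on the unsubstituted terminus, and the prenylborane transfers its dimethyl-substituted carbon to the aldehyde through a closed chair transition state, so the C4–C5 bond, the quaternary C4 with its vinyl group and the C5 carbinol are made together, the isopinocampheyl groups selecting the aldehyde face that gives (S) at C5.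

Step 6
Reactants: 14 (4S,5Z)-7-[(tert-butyldiphenylsilyl)oxy]-5-{[(4-methoxybenzyl)oxy]methyl}-3,3-dimethylhepta-1,5-dien-4-ol
Product: 15 (4S,5Z)-7-[(tert-butyldiphenylsilyl)oxy]-5-{[(4-methoxybenzyl)oxy]methyl}-3,3-dimethyl-4-[(triethylsilyl)oxy]hepta-1,5-diene
Conditions: Et3SiOTf, 2,6-lutidine, CH2Cl2, −78 °C to 0 °C
Reagents that add atoms: triethylsilyl trifluoromethanesulfonate, CC[Si](CC)(CC)OS(=O)(=O)C(F)(F)F
Why: Silylation of the hindered neopentyl-type secondary alcohol with a silyl triflate and a non-nucleophilic base; the triethylsilyl ether does not chelate and can later be removed beside the tert-butyldiphenylsilyl ether, and C5 is not touched.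

Step 7
Reactants: 15 (4S,5Z)-7-[(tert-butyldiphenylsilyl)oxy]-5-{[(4-methoxybenzyl)oxy]methyl}-3,3-dimethyl-4-[(triethylsilyl)oxy]hepta-1,5-diene
Product: 16 (2Z)-4-[(tert-butyldiphenylsilyl)oxy]-2-{(1S)-2,2-dimethyl-1-[(triethylsilyl)oxy]but-3-en-1-yl}but-2-en-1-ol
Conditions: DDQ, CH2Cl2/pH 7 buffer, 0 °C
Reagents that add atoms: none
Why: Oxidative cleavage of the 4-methoxybenzyl ether by DDQ (hydride abstraction from the electron-rich benzylic position, then hydrolysis) in a buffered two-phase medium leaves both silyl ethers and both alkenes untouched.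

Step 8
Reactants: 16 (2Z)-4-[(tert-butyldiphenylsilyl)oxy]-2-{(1S)-2,2-dimethyl-1-[(triethylsilyl)oxy]but-3-en-1-yl}but-2-en-1-ol
Product: 17 (2E)-4-[(tert-butyldiphenylsilyl)oxy]-2-{(1S)-2,2-dimethyl-1-[(triethylsilyl)oxy]but-3-en-1-yl}but-2-enal
Conditions: MnO2, CH2Cl2, rt
Reagents that add atoms: none
Why: MnO2 oxidation, selective for the primary allylic alcohol, gives the enal without touching C5, and the geometry carried through (C8 anti to the formyl group, syn to C5) is also the thermodynamically preferred one for a 2-substituted enal.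

Step 9
Reactants: 17 (2E)-4-[(tert-butyldiphenylsilyl)oxy]-2-{(1S)-2,2-dimethyl-1-[(triethylsilyl)oxy]but-3-en-1-yl}but-2-enal
Product: 19 (1S,2Z,3R,5R)-5-bromo-2-{2-[(tert-butyldiphenylsilyl)oxy]ethylidene}-4,4-dimethyl-3-[(triethylsilyl)oxy]cyclohexan-1-ol, via titanium alkoxide 18 (not isolated)
Conditions: TiBr4 (1.2 equiv), 2,6-di-tert-butyl-4-methylpyridine (0.3 equiv), CH2Cl2, −78 °C; aq NaHCO3
Reagents that add atoms: titanium tetrabromide, Br[Ti](Br)(Br)Br
Why: TiBr4 binds the aldehyde oxygen, the terminal vinyl carbon C2 adds to C1 and bromide from the titanium ate complex is captured at C3 anti to the new C–C bond, which is a Lewis acid halo-Prins (cationic carbonyl–alkene) cyclisation of a hex-5-enal to a cis-3-halocyclohexanol, a known reaction type. The ring C1–C6 closes through a chair with both vinyl carbons inside the ring (6-endo with respect to the alkene, exo with respect to the carbonyl). C5 controls both new centres: allylic 1,3-strain with the C8 methylene, which is syn to C5, turns the C5 hydrogen into the plane of the C6=C7 bond and the triethylsilyloxy group into the axial position, where it blocks the axial sites of C1 and C3 on its face. The carbonyl therefore reacts through its s-cis rotamer with oxygen equatorial at C1, and bromide enters C3 equatorially, so O–C1 and Br–C3 end cis to each other and trans to O–C5. The step needs attack at C1 and not at C7 of the enal, and halide capture ahead of a 1,2-methyl shift from C4; the shielded trisubstituted C7, the absence of hydrogen on C4 (no ene pathway), the low temperature and the bromide-rich counter-ion should secure this. The hindered pyridine base removes traces of HBr so that both silyl ethers survive.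

Step 10
Reactants: 19 (1S,2Z,3R,5R)-5-bromo-2-{2-[(tert-butyldiphenylsilyl)oxy]ethylidene}-4,4-dimethyl-3-[(triethylsilyl)oxy]cyclohexan-1-ol
Product: 20 (1S,2Z,3R,5R)-5-bromo-2-{2-[(tert-butyldiphenylsilyl)oxy]ethylidene}-4,4-dimethyl-3-[(triethylsilyl)oxy]cyclohexyl acetate
Conditions: Ac2O, pyridine, DMAP (cat.), CH2Cl2, 0 °C to rt
Reagents that add atoms: acetic anhydride, CC(=O)OC(C)=O
Why: DMAP-catalysed acylation of the equatorial secondary alcohol installs the acetate of the target with the C1 configuration unchanged.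

Step 11
Reactants: 20 (1S,2Z,3R,5R)-5-bromo-2-{2-[(tert-butyldiphenylsilyl)oxy]ethylidene}-4,4-dimethyl-3-[(triethylsilyl)oxy]cyclohexyl acetate
Product: 21 (1S,2E,3R,5R)-5-bromo-2-{2-[(tert-butyldiphenylsilyl)oxy]ethylidene}-3-hydroxy-4,4-dimethylcyclohexyl acetate (C8 still syn to C5; only the descriptor changes)
Conditions: PPTS, MeOH/CH2Cl2, 0 °C to rt
Reagents that add atoms: none
Why: Acid-catalysed methanolysis of the triethylsilyl ether, which is cleaved far faster than the tert-butyldiphenylsilyl ether under these conditions, frees the C5 hydroxyl while the acetate and the secondary bromide are inert.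

Step 12
Reactants: 21 (1S,2E,3R,5R)-5-bromo-2-{2-[(tert-butyldiphenylsilyl)oxy]ethylidene}-3-hydroxy-4,4-dimethylcyclohexyl acetate
Product: 23 (1S,2Z,3R,5R)-5-bromo-2-{2-[(tert-butyldiphenylsilyl)oxy]ethylidene}-3-chloro-4,4-dimethylcyclohexyl acetate, via C5 mesylate 22 (not isolated)
Conditions: MsCl, Et3N, CH2Cl2, −40 °C; LiCl, THF, −40 °C to 0 °C
Reagents that add atoms: lithium chloride, [Li+].[Cl-]
Why: Sulfonylation followed by chloride substitution of the allylic sulfonate in its ionising (SN1-type, ion-pair) mode: backside displacement at the neopentyl-type C5 is blocked, the axial C–O bond is aligned with the C6=C7 π system for ionisation, and chloride returns to C5 along the same axial trajectory, anti to the equatorial acetate and bromide, because an equatorial chloride would suffer allylic 1,3-strain with C8, while attack at C7 is disfavoured by the electron-withdrawing silyloxymethyl group there; the net result is retention at C5.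

Step 13
Reactants: 23 (1S,2Z,3R,5R)-5-bromo-2-{2-[(tert-butyldiphenylsilyl)oxy]ethylidene}-3-chloro-4,4-dimethylcyclohexyl acetate
Product: 24 (1S,2Z,3R,5R)-5-bromo-3-chloro-2-(2-hydroxyethylidene)-4,4-dimethylcyclohexyl acetate
Conditions: HF·pyridine, pyridine, THF, 0 °C to rt
Reagents that add atoms: none
Why: Fluoride-mediated cleavage of the silyl ether with buffered HF·pyridine is mild enough to leave the acetate, the allylic chloride and the secondary bromide in place.

Step 14
Reactants: 24 (1S,2Z,3R,5R)-5-bromo-3-chloro-2-(2-hydroxyethylidene)-4,4-dimethylcyclohexyl acetate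
Product: 26 (1S,2Z,3R,5R)-5-bromo-2-(2-bromoethylidene)-3-chloro-4,4-dimethylcyclohexyl acetate, via alkoxyphosphonium bromide 25 (not isolated)
Conditions: CBr4, PPh3, CH2Cl2, 0 °C
Reagents that add atoms: carbon tetrabromide, BrC(Br)(Br)Br
Why: Appel reaction: the primary allylic alcohol is activated as its alkoxyphosphonium salt and displaced by bromide in an SN2 reaction at C8, the alternative SN2′ site C6 being fully substituted and the stereocentres remote.

Compound list
1 | but-2-yne-1,4-diol | OCC#CCO | starting material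
2 | sodium 4-hydroxybut-2-yn-1-olate | [Na+].[O-]CC#CCO | intermediate
3 | 4-[(4-methoxybenzyl)oxy]but-2-yn-1-ol | COc1ccc(COCC#CCO)cc1 | intermediate
4 | sodium 2,2-bis(2-methoxyethoxy)-3-{[(4-methoxybenzyl)oxy]methyl}-2,5-dihydro-1,2-oxaluminol-2-uide (Al on C6, ring O on C8) | [Na+].COCCO[Al-]1(OCCOC)OCC=C1COCc1ccc(OC)cc1 | intermediate
5 | (2Z)-3-iodo-4-[(4-methoxybenzyl)oxy]but-2-en-1-ol (I on C6, syn to C8) | OC/C=C(\I)COCc1ccc(OC)cc1 | intermediate
6 | tert-butyl({(2Z)-3-iodo-4-[(4-methoxybenzyl)oxy]but-2-en-1-yl}oxy)diphenylsilane | COc1ccc(COC/C(I)=C/CO[Si](c2ccccc2)(c2ccccc2)C(C)(C)C)cc1 | intermediate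
7 | N,N-dimethylformamide | CN(C)C=O | starting material
8 | alkenyllithium from 6 (Li in place of I on C6, syn to C8) | [Li]/C(COCc1ccc(OC)cc1)=C\CO[Si](c1ccccc1)(c1ccccc1)C(C)(C)C | intermediate
9 | lithium hemiaminal alkoxide from 8 and DMF (C5 bears OLi and NMe2) | [Li]OC(N(C)C)/C(COCc1ccc(OC)cc1)=C\CO[Si](c1ccccc1)(c1ccccc1)C(C)(C)C | intermediate
10 | (2Z)-4-[(tert-butyldiphenylsilyl)oxy]-2-{[(4-methoxybenzyl)oxy]methyl}but-2-enal (formyl carbon C5 syn to C8) | O=C/C(COCc1ccc(OC)cc1)=C\CO[Si](c1ccccc1)(c1ccccc1)C(C)(C)C | intermediate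
11 | 3-methylbuta-1,2-diene | CC(C)=C=C | starting material
12 | (3-methylbut-2-en-1-yl)diisopinocampheylborane, isopinocampheyl groups from (+)-α-pinene | CC(C)=CCB([C@@H]1C[C@@H]2C[C@H]([C@H]1C)C2(C)C)[C@@H]1C[C@@H]2C[C@H]([C@H]1C)C2(C)C | intermediate
13 | diisopinocampheylborinate ester of 14 | COc1ccc(COC/C(=C/CO[Si](c2ccccc2)(c2ccccc2)C(C)(C)C)[C@@H](OB([C@@H]2C[C@@H]3C[C@H]([C@H]2C)C3(C)C)[C@@H]2C[C@@H]3C[C@H]([C@H]2C)C3(C)C)C(C)(C)C=C)cc1 | intermediate
14 | (4S,5Z)-7-[(tert-butyldiphenylsilyl)oxy]-5-{[(4-methoxybenzyl)oxy]methyl}-3,3-dimethylhepta-1,5-dien-4-ol (C5 carbinol S; C8 syn to C5) | COc1ccc(COC/C(=C/CO[Si](c2ccccc2)(c2ccccc2)C(C)(C)C)[C@@H](O)C(C)(C)C=C)cc1 | intermediate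
15 | (4S,5Z)-7-[(tert-butyldiphenylsilyl)oxy]-5-{[(4-methoxybenzyl)oxy]methyl}-3,3-dimethyl-4-[(triethylsilyl)oxy]hepta-1,5-diene | COc1ccc(COC/C(=C/CO[Si](c2ccccc2)(c2ccccc2)C(C)(C)C)[C@@H](O[Si](CC)(CC)CC)C(C)(C)C=C)cc1 | intermediate
16 | (2Z)-4-[(tert-butyldiphenylsilyl)oxy]-2-{(1S)-2,2-dimethyl-1-[(triethylsilyl)oxy]but-3-en-1-yl}but-2-en-1-ol | OC/C(=C/CO[Si](c1ccccc1)(c1ccccc1)C(C)(C)C)[C@@H](O[Si](CC)(CC)CC)C(C)(C)C=C | intermediate
17 | (2E)-4-[(tert-butyldiphenylsilyl)oxy]-2-{(1S)-2,2-dimethyl-1-[(triethylsilyl)oxy]but-3-en-1-yl}but-2-enal (key-step precursor; C8 syn to C5) | O=C/C(=C/CO[Si](c1ccccc1)(c1ccccc1)C(C)(C)C)[C@@H](O[Si](CC)(CC)CC)C(C)(C)C=C | intermediate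
18 | tribromotitanium alkoxide of 19 | Br[Ti](Br)(Br)O[C@H]1C[C@@H](Br)C(C)(C)[C@H](O[Si](CC)(CC)CC)/C1=C\CO[Si](c1ccccc1)(c1ccccc1)C(C)(C)C | intermediate
19 | (1S,2Z,3R,5R)-5-bromo-2-{2-[(tert-butyldiphenylsilyl)oxy]ethylidene}-4,4-dimethyl-3-[(triethylsilyl)oxy]cyclohexan-1-ol (key-step product; OH and Br cis, both trans to OSiEt3; C8 syn to C5) | O[C@H]1C[C@@H](Br)C(C)(C)[C@H](O[Si](CC)(CC)CC)/C1=C\CO[Si](c1ccccc1)(c1ccccc1)C(C)(C)C | intermediate
20 | (1S,2Z,3R,5R)-5-bromo-2-{2-[(tert-butyldiphenylsilyl)oxy]ethylidene}-4,4-dimethyl-3-[(triethylsilyl)oxy]cyclohexyl acetate | CC(=O)O[C@H]1C[C@@H](Br)C(C)(C)[C@H](O[Si](CC)(CC)CC)/C1=C\CO[Si](c1ccccc1)(c1ccccc1)C(C)(C)C | intermediate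
21 | (1S,2E,3R,5R)-5-bromo-2-{2-[(tert-butyldiphenylsilyl)oxy]ethylidene}-3-hydroxy-4,4-dimethylcyclohexyl acetate (C8 syn to C5) | CC(=O)O[C@H]1C[C@@H](Br)C(C)(C)[C@H](O)/C1=C\CO[Si](c1ccccc1)(c1ccccc1)C(C)(C)C | intermediate
22 | C5 methanesulfonate of 21 | CC(=O)O[C@H]1C[C@@H](Br)C(C)(C)[C@H](OS(C)(=O)=O)/C1=C\CO[Si](c1ccccc1)(c1ccccc1)C(C)(C)C | intermediate
23 | (1S,2Z,3R,5R)-5-bromo-2-{2-[(tert-butyldiphenylsilyl)oxy]ethylidene}-3-chloro-4,4-dimethylcyclohexyl acetate (Cl axial, trans to OAc and Br) | CC(=O)O[C@H]1C[C@@H](Br)C(C)(C)[C@H](Cl)/C1=C\CO[Si](c1ccccc1)(c1ccccc1)C(C)(C)C | intermediate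
24 | (1S,2Z,3R,5R)-5-bromo-3-chloro-2-(2-hydroxyethylidene)-4,4-dimethylcyclohexyl acetate | CC(=O)O[C@H]1C[C@@H](Br)C(C)(C)[C@H](Cl)/C1=C\CO | intermediate
25 | alkoxy(triphenyl)phosphonium bromide of 24 | CC(=O)O[C@H]1C[C@@H](Br)C(C)(C)[C@H](Cl)/C1=C\CO[P+](c1ccccc1)(c1ccccc1)c1ccccc1.[Br-] | intermediate
26 | (1S,2Z,3R,5R)-5-bromo-2-(2-bromoethylidene)-3-chloro-4,4-dimethylcyclohexyl acetate | CC(=O)O[C@H]1C[C@@H](Br)C(C)(C)[C@H](Cl)/C1=C\CBr | target

Total step count: 14
Longest linear sequence: 14 steps, from 1 to 26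

Steps most likely to fail

Step 9 (halo-Prins cyclisation). The conjugated aldehyde–TiBr4 complex may cyclise too slowly at −78 °C. If the mixture has to be warmed, three processes could take over: a 1,2-methyl shift from C4 to the developing C3 cation, attack of the vinyl group on C7 instead of C1, and Lewis acid cleavage of the triethylsilyl ether. The fallback sets out from 17. Ac2O with catalytic LiBF4 should convert the aldehyde into the geminal diacetate F1. SnBr4 in CH2Cl2 at −78 °C should then ionise one acetate to an acetoxycarbenium ion, a stronger electrophile than the metal-bound enal. This ion should close the same C1–C2 bond through the same chair at lower temperature, with bromide returned from the stannate to C3. The product is the acetate 20, where the route is rejoined, and step 10 is then not needed.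

Step 12 (chlorination at C5). The allyl cation may take up chloride at C7 with the double bond moving into the ring (allylic transposition), or it may lose a proton to give a diene. The fallback sets out from 21. Thionyl chloride without base should give the covalent chlorosulfite F2. Its decomposition under TiCl4 catalysis (CH2Cl2, −78 °C to 0 °C) should hand chloride back from the leaving group to the same face of C5 (internal return, retention), so the outcome no longer depends on external chloride finding the right terminus. The route is rejoined at 23.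

Step 5 (asymmetric reverse prenylation, together with the sensitive enal from step 4). The (Z)-enal 10 may isomerise to the more stable (E) isomer before it is captured, which would place C8 anti to C5, or the allylboration of this α-branched enal may show poor facial selectivity. The fallback sets out from 6. The alkenyllithium 8 is generated as in step 4 and added to 2,2-dimethylbut-3-enal F3, itself made from prenylmagnesium chloride and 7. This forms the C5–C6 bond instead of the C4–C5 bond and avoids any (Z)-enal. The resulting racemic alcohol F4 is oxidised with Dess–Martin periodinane to the dienone F5. Corey–Bakshi–Shibata reduction (BH3·SMe2, methyl-oxazaborolidine) then sets C5; the catalyst enantiomer is the one that delivers the (S) carbinol, to be confirmed by Mosher ester analysis because the two ketone substituents are of similar size. The route is rejoined at 14.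

Further compounds
F1 | step 9 | (2E)-4-[(tert-butyldiphenylsilyl)oxy]-2-{(1S)-2,2-dimethyl-1-[(triethylsilyl)oxy]but-3-en-1-yl}but-2-ene-1,1-diyl diacetate | CC(=O)OC(OC(C)=O)/C(=C/CO[Si](c1ccccc1)(c1ccccc1)C(C)(C)C)[C@@H](O[Si](CC)(CC)CC)C(C)(C)C=C
F2 | step 12 | C5 chlorosulfite of 21 | CC(=O)O[C@H]1C[C@@H](Br)C(C)(C)[C@H](OS(Cl)=O)/C1=C\CO[Si](c1ccccc1)(c1ccccc1)C(C)(C)C
F3 | step 5 | 2,2-dimethylbut-3-enal | C=CC(C)(C)C=O
F4 | step 5 | racemic (5Z)-7-[(tert-butyldiphenylsilyl)oxy]-5-{[(4-methoxybenzyl)oxy]methyl}-3,3-dimethylhepta-1,5-dien-4-ol | COc1ccc(COC/C(=C/CO[Si](c2ccccc2)(c2ccccc2)C(C)(C)C)C(O)C(C)(C)C=C)cc1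
F5 | step 5 | (5Z)-7-[(tert-butyldiphenylsilyl)oxy]-5-{[(4-methoxybenzyl)oxy]methyl}-3,3-dimethylhepta-1,5-dien-4-one | COc1ccc(COC/C(=C/CO[Si](c2ccccc2)(c2ccccc2)C(C)(C)C)C(=O)C(C)(C)C=C)cc1
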